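The readings are simulated on assumed constants; noise was put on by code.

The kineticist opened the meeting by laying out the flasks eta, theta, delta and beta, which share one charge of G and differ in temperature; eta is cooled at 6.0 min.

in all of them: E 20 mM
- autumn: G 0.54 equiv; temperature 55 °C; run made earlier
- summer: G 1.2 equiv; temperature 88 °C; run made earlier
- eta: G 0.800 equiv; at 100 °C until 6.0 min, from then on at 40 °C; time 12 min
- theta: G 0.800 equiv; temperature 40 °C; time 12 min
- delta: G 0.800 equiv; temperature 70 °C; time 12 min
- beta: G 0.800 equiv; temperature 100 °C; time 12 min

autumn run (percent of the E charged)

| time / min | L / % |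
|---|---|
| 0.333 | 11.4 |
| 1.00 | 21.8 |
| 1.33 | 25.8 |
| 2.50 | 32.7 |
| 4.00 | 32.8 |
| 5.00 | 34.4 |
| 6.00 | 33.0 |

summer run (percent of the E charged)

| time / s | L / % |
|---|---|
| 10.0 | 37.2 |
| 12.0 | 42.2 |
| 15.0 | 46.0 |
| 30.0 | 63.6 |
| 40.0 | 68.7 |
| 60.0 | 76.1 |

(each reading ± 1 percentage point)

- the analysis behind the earlier runs scatters by 1 percentage point, standard deviation

- which flask leads in amount of L, in percent of the E charged ("all alike" within 1.5 percentage points) (eta / theta / delta / beta / all alike)
- how much L is there at the end, in percent of the E charged: eta
- how much L is there at the end, in percent of the E charged: theta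
- how much L is there at the end, in percent of the E charged: delta
- how much L is there at the end, in percent of the E charged: beta

She reported that the autumn readings stand flat within their scatter from 2.50 min on, the last of them averaging 33.2 % of the E charged, with G charged at 0.54 equiv. Dividing the two gave 0.615, and she proposed to carry this number as the return on G: the fraction of E standing as L at the plateau per equivalent of G charged, a yield reckoned on G.

The process chemist objected that temperature might move it. She answered that the last summer reading, still rising, gives 0.634, close to the autumn value. In powers of ten, the pace to the first reading per equivalent of G rose by 0.467 from the autumn run to the summer run, which differ in temperature and in G, far more than this ratio of L to G, which rose by 0.0131.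

Her own reckoning was therefore 49.2 % of L in each of the flasks at this charge of G, and so no clear leader. Her estimate, scaling the autumn time of flattening to 40 °C at that pace, put the plateau of theta near 4.08 min, earlier than 12 min.

The forecaster differed, holding that “G is lost in a side path”. The forecast named beta as leader, with eta 64.5 %, theta 38.5 %, delta 54.5 % and beta 65 %.

The outcome is all alike: eta 54.3 %, theta 54.7 %, delta 55.3 %, beta 54.3 %.

    E + L → D (k = 4.80 /M/min, Ea = 46.0 kJ/mol)
    E + G → L, rate k2*[E]^0.5*[G] (k = 2.12 /M^0.5/min, Ea = 43.0 kJ/mol)
    (constants at 40 °C)

From the coldest flask to the hottest, the making of L speeds up by a factor of 14 and its passing with E into D by 17. The return on G in eta comes to 0.679, above the 0.615 carried from autumn. A further flask, like eta but charged with 0.200 equiv of G, has a reckoned L of 12.3 %. It ends with L at 0.0376 % and E at 60.0 %.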